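The piperidine ring (N1, C2, C3, C4, C4a, C8a) is closed last, by forming N1–C8a on a preformed cyclohexene ring. The key step is an intramolecular Mitsunobu N-alkylation: the tosylamide nitrogen displaces the allylic C8a hydroxyl of a 2-alkyl-3-hydroxycyclohexenyl triflate with inversion, so a CBS-set carbinol fixes C8a with H8a syn to the C2 methyl and C3 oxygen, themselves installed together by aminohydroxylation of ethyl crotonate. The step exploits that C8a is at once the N-bearing ring-fusion atom of the piperidine ring and allylic to C4a=C5 of the carbocycle. The C5 triflate then receives the side chain by B-alkyl Suzuki coupling, and the C3 hydroxyl directs one hydrogenation that sets C4a and C5.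

Key step: step 9

Remark: ring atoms are numbered as in decahydroquinoline (N1, C2, C3, C4, C4a, C5–C8, C8a), side-chain carbons C1′–C8′; the target is read as (2R,3R,4aS,5S,8aR,5′R).

Step 1
Reactants: 1 ethyl (E)-but-2-enoate
Product: 2 ethyl (2S,3R)-2-hydroxy-3-(4-methylphenylsulfonamido)butanoate
Conditions: chloramine-T (TsNClNa·3H2O), K2OsO2(OH)4 (cat.), (DHQD)2PHAL (cat.), t-BuOH/H2O, rt
Reagents that add atoms: chloramine-T, Cc1ccc(cc1)S(=O)(=O)[N-]Cl.[Na+]; water, O
Why: Sharpless asymmetric aminohydroxylation adds N and O syn across the E-alkene, with nitrogen at the β-carbon and the face chosen by (DHQD)2PHAL, which should set the future C2 (R) and C3 together as the syn amino alcohol (the crystalline sulfonamide should allow enrichment by recrystallisation).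

Step 2
Reactants: 2 ethyl (2S,3R)-2-hydroxy-3-(4-methylphenylsulfonamido)butanoate
Product: 3 ethyl (2S,3R)-3-(4-methylphenylsulfonamido)-2-(triethylsilyloxy)butanoate
Conditions: TESCl, imidazole, DMF, 0 °C to rt
Reagents that add atoms: chlorotriethylsilane, CC[Si](Cl)(CC)CC
Why: Standard O-silylation; the secondary alcohol reacts while the sulfonamide N–H stays free, and the silyl ether later prevents aziridine formation in the Mitsunobu step.

Step 3
Reactants: 3 ethyl (2S,3R)-3-(4-methylphenylsulfonamido)-2-(triethylsilyloxy)butanoate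
Product: 4 (2S,3R)-3-(4-methylphenylsulfonamido)-2-(triethylsilyloxy)butanal
Conditions: DIBAL-H (i-Bu2AlH, 2.2 equiv), CH2Cl2, −78 °C; aq. potassium sodium tartrate
Reagents that add atoms: none
Why: Partial DIBAL-H reduction of an α-silyloxy ester stops at the chelated tetrahedral intermediate at −78 °C and should give the aldehyde (used crude) without touching the stereocenters.

Step 4
Reactants: 5 (R)-2-propyloxirane; 6 allylmagnesium bromide
Product: 7 (R)-oct-7-en-4-ol
Conditions: CuI (10 mol%), THF, −30 to 0 °C; aq. NH4Cl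
Reagents that add atoms: none
Why: Copper-catalysed Grignard opening of the terminal epoxide at its CH2 carbon leaves the bought stereocenter (future C5′) untouched.

Step 5
Reactants: 7 (R)-oct-7-en-4-ol
Product: 8 (R)-tert-butyldimethyl(oct-7-en-4-yloxy)silane
Conditions: TBSCl, imidazole, DMF, rt
Reagents that add atoms: tert-butylchlorodimethylsilane, CC(C)(C)[Si](C)(C)Cl
Why: Standard silylation; the TBS ether masks the C5′ hydroxyl until the final acid step.

Step 6
Reactants: 9 cyclohexane-1,3-dione; 4 (2S,3R)-3-(4-methylphenylsulfonamido)-2-(triethylsilyloxy)butanal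
Product: 11 2-[(2R,3R)-3-(4-methylphenylsulfonamido)-2-(triethylsilyloxy)butyl]cyclohexane-1,3-dione, via alkylidene dione 10 (not isolated)
Conditions: Hantzsch ester (1.1 equiv), L-proline (20 mol%), CH2Cl2, rt
Reagents that add atoms: none
Why: Ramachary reductive alkylation (proline-catalysed Knoevenagel condensation, then Hantzsch-ester transfer hydrogenation of the alkylidene dione) joins C4 to C4a under near-neutral conditions that should not epimerise the α-silyloxy center.

Step 7
Reactants: 11 2-[(2R,3R)-3-(4-methylphenylsulfonamido)-2-(triethylsilyloxy)butyl]cyclohexane-1,3-dione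
Product: 12 2-[(2R,3R)-3-(4-methylphenylsulfonamido)-2-(triethylsilyloxy)butyl]-3-oxocyclohex-1-en-1-yl trifluoromethanesulfonate
Conditions: Tf2O (1.1 equiv), 2,6-lutidine, CH2Cl2, −78 °C
Reagents that add atoms: trifluoromethanesulfonic anhydride, O=S(=O)(OS(=O)(=O)C(F)(F)F)C(F)(F)F
Why: O-triflation of the enolised 1,3-dione (both carbonyls are equivalent) gives the vinylogous triflate, which differentiates the future C5 (triflate) from C8a (ketone); the weakly nucleophilic sulfonamide does not compete at −78 °C.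

Step 8
Reactants: 12 2-[(2R,3R)-3-(4-methylphenylsulfonamido)-2-(triethylsilyloxy)butyl]-3-oxocyclohex-1-en-1-yl trifluoromethanesulfonate
Product: 13 (3S)-3-hydroxy-2-[(2R,3R)-3-(4-methylphenylsulfonamido)-2-(triethylsilyloxy)butyl]cyclohex-1-en-1-yl trifluoromethanesulfonate
Conditions: (R)-Me-CBS oxazaborolidine (0.3 equiv), BH3·SMe2, THF, −30 °C; MeOH quench
Reagents that add atoms: none
Why: Corey–Bakshi–Shibata reduction delivers hydride to the ketone face dictated by the catalyst, with the α-substituted alkenyl arm as the large group, and should give the (S)-carbinol at the future C8a under catalyst control.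

Step 9
Reactants: 13 (3S)-3-hydroxy-2-[(2R,3R)-3-(4-methylphenylsulfonamido)-2-(triethylsilyloxy)butyl]cyclohex-1-en-1-yl trifluoromethanesulfonate
Product: 14 (2R,3R,8aR)-2-methyl-1-(4-methylphenylsulfonyl)-3-(triethylsilyloxy)-1,2,3,4,6,7,8,8a-octahydroquinolin-5-yl trifluoromethanesulfonate
Conditions: PPh3, DIAD, THF (0.02 M), 0 °C to rt
Reagents that add atoms: none
Why: PPh3 and DIAD form the betaine, which deprotonates the sulfonamide N1–H and converts the C8a hydroxyl into an alkoxyphosphonium leaving group that the sulfonamide anion displaces intramolecularly. The closest known reaction type is the Fukuyama–Mitsunobu (intramolecular sulfonamide Mitsunobu) closure of 2,6-disubstituted piperidines. The ring N1–C2–C3–C4–C4a–C8a closes in a 6-exo-tet mode by backside attack at the allylic carbon C8a. C8a is the only new stereocenter and is set by inversion of the CBS-derived (S)-carbinol, which places H8a on the face of the C2 methyl and C3 oxygen; C2 and C3 are not touched. The step needs direct SN2 at C8a to win over SN2′ attack at C5, ionisation and elimination: C5 is fully substituted and its triflate destabilises an allyl cation, while the allylic π system accelerates direct displacement. Aziridine formation is excluded because O3 is silylated, and a chair-like transition state with the C2 methyl axial (relief of A(1,3) strain against the N-sulfonyl group) matches the required 2,6-trans arrangement.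

Step 10
Reactants: 14 (2R,3R,8aR)-2-methyl-1-(4-methylphenylsulfonyl)-3-(triethylsilyloxy)-1,2,3,4,6,7,8,8a-octahydroquinolin-5-yl trifluoromethanesulfonate; 8 (R)-tert-butyldimethyl(oct-7-en-4-yloxy)silane
Product: 16 (2R,3R,8aR)-5-[(5R)-5-(tert-butyldimethylsilyloxy)octyl]-2-methyl-1-(4-methylphenylsulfonyl)-3-(triethylsilyloxy)-1,2,3,4,6,7,8,8a-octahydroquinoline, via alkyl-9-BBN borane 15 (not isolated)
Conditions: 8, 9-BBN, THF, 0 °C to rt; then 14, Pd(dppf)Cl2 (5 mol%), K3PO4 (3 M aq.), DMF, rt to 50 °C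
Reagents that add atoms: none
Why: Anti-Markovnikov hydroboration followed by B-alkyl Suzuki–Miyaura coupling with the alkenyl triflate forms C5–C1′; the nitrogen is fully substituted at this stage, so it cannot interfere.

Step 11
Reactants: 16 (2R,3R,8aR)-5-[(5R)-5-(tert-butyldimethylsilyloxy)octyl]-2-methyl-1-(4-methylphenylsulfonyl)-3-(triethylsilyloxy)-1,2,3,4,6,7,8,8a-octahydroquinoline
Product: 17 (2R,3R,8aR)-5-[(5R)-5-(tert-butyldimethylsilyloxy)octyl]-2-methyl-1-(4-methylphenylsulfonyl)-1,2,3,4,6,7,8,8a-octahydroquinolin-3-ol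
Conditions: PPTS (0.2 equiv), MeOH/CH2Cl2, 0 °C to rt
Reagents that add atoms: none
Why: Mild acid methanolysis should cleave the triethylsilyl ether much faster than the secondary TBS ether, freeing only the C3 hydroxyl.

Step 12
Reactants: 17 (2R,3R,8aR)-5-[(5R)-5-(tert-butyldimethylsilyloxy)octyl]-2-methyl-1-(4-methylphenylsulfonyl)-1,2,3,4,6,7,8,8a-octahydroquinolin-3-ol
Product: 18 (2R,3R,4aS,5S,8aR)-5-[(5R)-5-(tert-butyldimethylsilyloxy)octyl]-2-methyl-1-(4-methylphenylsulfonyl)decahydroquinolin-3-ol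
Conditions: [Ir(cod)(PCy3)(py)]PF6 (10–20 mol%), H2 (1–10 bar), CH2Cl2, rt
Reagents that add atoms: none
Why: Hydroxyl-directed hydrogenation: the homoallylic C3–OH binds the cationic iridium and should deliver both hydrogens to C4a=C5 on its own face (the face of H8a), setting C4a and C5 in one event with the ring fusion cis and H5 cis to H4a, while the non-coordinating, pseudoaxial N-sulfonyl group shields the other face.

Step 13
Reactants: 18 (2R,3R,4aS,5S,8aR)-5-[(5R)-5-(tert-butyldimethylsilyloxy)octyl]-2-methyl-1-(4-methylphenylsulfonyl)decahydroquinolin-3-ol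
Product: 20 tert-butyl (2R,3R,4aS,5S,8aR)-5-[(5R)-5-(tert-butyldimethylsilyloxy)octyl]-3-hydroxy-2-methyloctahydroquinoline-1(2H)-carboxylate, via free amine 19 (not isolated)
Conditions: Na/naphthalene (sodium naphthalenide), DME, −78 °C; MeOH quench; then Boc2O, NaHCO3, THF/H2O, rt to 40 °C
Reagents that add atoms: di-tert-butyl dicarbonate, CC(C)(C)OC(=O)OC(=O)OC(C)(C)C
Why: Single-electron reductive cleavage of the N–S bond frees the amine without touching the silyl ether or the stereocenters, and carbamoylation in the same pot is N-selective in the absence of an acylation catalyst.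

Step 14
Reactants: 20 tert-butyl (2R,3R,4aS,5S,8aR)-5-[(5R)-5-(tert-butyldimethylsilyloxy)octyl]-3-hydroxy-2-methyloctahydroquinoline-1(2H)-carboxylate; 21 (E)-oct-2-enoic acid
Product: 22 tert-butyl (2R,3R,4aS,5S,8aR)-5-[(5R)-5-(tert-butyldimethylsilyloxy)octyl]-2-methyl-3-[(2E)-oct-2-enoyloxy]octahydroquinoline-1(2H)-carboxylate
Conditions: EDC·HCl, DMAP, CH2Cl2, 0 °C to rt
Reagents that add atoms: none
Why: Steglich-type esterification acylates the only free hydroxyl (C3) with retention at C3, the nitrogen and the C5′ oxygen both being protected.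

Step 15
Reactants: 22 tert-butyl (2R,3R,4aS,5S,8aR)-5-[(5R)-5-(tert-butyldimethylsilyloxy)octyl]-2-methyl-3-[(2E)-oct-2-enoyloxy]octahydroquinoline-1(2H)-carboxylate
Product: 23 (2R,3R,4aS,5S,8aR)-5-[(5R)-5-hydroxyoctyl]-2-methyldecahydroquinolin-3-yl (2E)-oct-2-enoate
Conditions: TFA/H2O (9:1), 0 °C to rt; then aq. NaHCO3/MeOH
Reagents that add atoms: none
Why: Acidolysis removes the Boc group and the secondary TBS ether in one operation while the protonated amine cannot attack the enoate, and the mild basic work-up should free the base and cleave any trifluoroacetate at C5′.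

Compound list
1 | ethyl (E)-but-2-enoate | C/C=C/C(=O)OCC | starting material
2 | ethyl (2S,3R)-2-hydroxy-3-(4-methylphenylsulfonamido)butanoate | C[C@@H](NS(=O)(=O)c1ccc(C)cc1)[C@H](O)C(=O)OCC | intermediate
3 | ethyl (2S,3R)-3-(4-methylphenylsulfonamido)-2-(triethylsilyloxy)butanoate | C[C@@H](NS(=O)(=O)c1ccc(C)cc1)[C@H](O[Si](CC)(CC)CC)C(=O)OCC | intermediate
4 | (2S,3R)-3-(4-methylphenylsulfonamido)-2-(triethylsilyloxy)butanal | C[C@@H](NS(=O)(=O)c1ccc(C)cc1)[C@H](O[Si](CC)(CC)CC)C=O | intermediate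
5 | (R)-2-propyloxirane | CCC[C@@H]1CO1 | starting material
6 | allylmagnesium bromide | C=CC[Mg]Br | starting material
7 | (R)-oct-7-en-4-ol | C=CCC[C@H](O)CCC | intermediate
8 | (R)-tert-butyldimethyl(oct-7-en-4-yloxy)silane | C=CCC[C@H](O[Si](C)(C)C(C)(C)C)CCC | intermediate
9 | cyclohexane-1,3-dione | O=C1CCCC(=O)C1 | starting material
10 | 2-[(2R,3R)-3-(4-methylphenylsulfonamido)-2-(triethylsilyloxy)butylidene]cyclohexane-1,3-dione (not isolated) | C[C@@H](NS(=O)(=O)c1ccc(C)cc1)[C@H](O[Si](CC)(CC)CC)C=C1C(=O)CCCC1=O | intermediate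
11 | 2-[(2R,3R)-3-(4-methylphenylsulfonamido)-2-(triethylsilyloxy)butyl]cyclohexane-1,3-dione | C[C@@H](NS(=O)(=O)c1ccc(C)cc1)[C@H](O[Si](CC)(CC)CC)CC1C(=O)CCCC1=O | intermediate
12 | 2-[(2R,3R)-3-(4-methylphenylsulfonamido)-2-(triethylsilyloxy)butyl]-3-oxocyclohex-1-en-1-yl trifluoromethanesulfonate | C[C@@H](NS(=O)(=O)c1ccc(C)cc1)[C@H](O[Si](CC)(CC)CC)CC1=C(OS(=O)(=O)C(F)(F)F)CCCC1=O | intermediate
13 | (3S)-3-hydroxy-2-[(2R,3R)-3-(4-methylphenylsulfonamido)-2-(triethylsilyloxy)butyl]cyclohex-1-en-1-yl trifluoromethanesulfonate | C[C@@H](NS(=O)(=O)c1ccc(C)cc1)[C@H](O[Si](CC)(CC)CC)CC1=C(OS(=O)(=O)C(F)(F)F)CCC[C@@H]1O | intermediate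
14 | (2R,3R,8aR)-2-methyl-1-(4-methylphenylsulfonyl)-3-(triethylsilyloxy)-1,2,3,4,6,7,8,8a-octahydroquinolin-5-yl trifluoromethanesulfonate | CC[Si](CC)(CC)O[C@@H]1CC2=C(OS(=O)(=O)C(F)(F)F)CCC[C@H]2N(S(=O)(=O)c3ccc(C)cc3)[C@@H]1C | intermediate
15 | 9-[(5R)-5-(tert-butyldimethylsilyloxy)octyl]-9-borabicyclo[3.3.1]nonane (not isolated) | CCC[C@H](CCCCB1C2CCCC1CCC2)O[Si](C)(C)C(C)(C)C | intermediate
16 | (2R,3R,8aR)-5-[(5R)-5-(tert-butyldimethylsilyloxy)octyl]-2-methyl-1-(4-methylphenylsulfonyl)-3-(triethylsilyloxy)-1,2,3,4,6,7,8,8a-octahydroquinoline | CC[Si](CC)(CC)O[C@@H]1CC2=C(CCCC[C@H](O[Si](C)(C)C(C)(C)C)CCC)CCC[C@H]2N(S(=O)(=O)c3ccc(C)cc3)[C@@H]1C | intermediate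
17 | (2R,3R,8aR)-5-[(5R)-5-(tert-butyldimethylsilyloxy)octyl]-2-methyl-1-(4-methylphenylsulfonyl)-1,2,3,4,6,7,8,8a-octahydroquinolin-3-ol | O[C@@H]1CC2=C(CCCC[C@H](O[Si](C)(C)C(C)(C)C)CCC)CCC[C@H]2N(S(=O)(=O)c3ccc(C)cc3)[C@@H]1C | intermediate
18 | (2R,3R,4aS,5S,8aR)-5-[(5R)-5-(tert-butyldimethylsilyloxy)octyl]-2-methyl-1-(4-methylphenylsulfonyl)decahydroquinolin-3-ol | O[C@@H]1C[C@H]2[C@@H](CCCC[C@H](O[Si](C)(C)C(C)(C)C)CCC)CCC[C@H]2N(S(=O)(=O)c3ccc(C)cc3)[C@@H]1C | intermediate
19 | (2R,3R,4aS,5S,8aR)-5-[(5R)-5-(tert-butyldimethylsilyloxy)octyl]-2-methyldecahydroquinolin-3-ol (not isolated) | O[C@@H]1C[C@H]2[C@@H](CCCC[C@H](O[Si](C)(C)C(C)(C)C)CCC)CCC[C@H]2N[C@@H]1C | intermediate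
20 | tert-butyl (2R,3R,4aS,5S,8aR)-5-[(5R)-5-(tert-butyldimethylsilyloxy)octyl]-3-hydroxy-2-methyloctahydroquinoline-1(2H)-carboxylate | O[C@@H]1C[C@H]2[C@@H](CCCC[C@H](O[Si](C)(C)C(C)(C)C)CCC)CCC[C@H]2N(C(=O)OC(C)(C)C)[C@@H]1C | intermediate
21 | (E)-oct-2-enoic acid | CCCCC/C=C/C(=O)O | starting material
22 | tert-butyl (2R,3R,4aS,5S,8aR)-5-[(5R)-5-(tert-butyldimethylsilyloxy)octyl]-2-methyl-3-[(2E)-oct-2-enoyloxy]octahydroquinoline-1(2H)-carboxylate | CCCCC/C=C/C(=O)O[C@@H]1C[C@H]2[C@@H](CCCC[C@H](O[Si](C)(C)C(C)(C)C)CCC)CCC[C@H]2N(C(=O)OC(C)(C)C)[C@@H]1C | intermediate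
23 | (2R,3R,4aS,5S,8aR)-5-[(5R)-5-hydroxyoctyl]-2-methyldecahydroquinolin-3-yl (2E)-oct-2-enoate | CCCCC/C=C/C(=O)O[C@@H]1C[C@H]2[C@@H](CCCC[C@H](O)CCC)CCC[C@H]2N[C@@H]1C | target

Total step count: 15. Longest linear sequence: 13 steps (steps 1–3 and 6–15); the side-chain fragment (steps 4–5) joins at step 10.

Steps most likely to fail

Step 9 (key step). The allylic alkoxyphosphonium may eliminate to a diene, or the hindered N-sec-alkyl sulfonamide may displace too slowly, so that the activated alcohol decomposes. The fallback replaces the Mitsunobu inversion by a Tsuji–Trost closure with net retention. It sets out from ketone 12, which is reduced with the enantiomeric (S)-Me-CBS catalyst and BH3·SMe2 to the (3R)-hydroxy triflate F1. B-alkyl Suzuki coupling of F1 with borane 15 (Pd(dppf)Cl2, K3PO4) gives the side-chain-bearing (R)-allylic alcohol F2, and methyl chloroformate/pyridine converts it into the allylic methyl carbonate F3. Pd(PPh3)4 in THF at 40 °C should then ionise the carbonate with inversion. The sulfonamide attacks the less substituted terminus C8a of the π-allyl on the face away from zerovalent palladium, and the route is rejoined at compound 16.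

Step 12. Hydrogen delivery to the tetrasubstituted C4a=C5 alkene may be slow, so that the catalyst deactivates, the alkene migrates, or some hydrogen adds from the face away from the hydroxyl. The fallback uses steric approach control on a heterogeneous catalyst instead of hydroxyl direction. It sets out from silyl ether 16, which is hydrogenated over 5% Rh/Al2O3 (H2, 50 bar, EtOAc); the pseudoaxial N-sulfonyl group on the cyclohexene should shield the face opposite to H8a. This gives the saturated silyl ether F4, and PPTS in MeOH then removes the triethylsilyl group to rejoin the route at compound 18.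

Step 14. Acylation of the hindered axial C3 hydroxyl next to the carbamate may be slow, which gives the activated octenoyl species time to lose its γ-proton and deconjugate to the β,γ-unsaturated ester. The fallback builds the enoate on the ester instead of transferring it. It sets out from alcohol 20, which is acylated with the small, non-deconjugating diethylphosphonoacetic acid (EDC·HCl, DMAP) to give the phosphonoacetate F5. A Masamune–Roush Horner–Wadsworth–Emmons reaction of F5 with hexanal (LiCl, DBU, MeCN) should then give the E-enoate, rejoining the route at compound 22.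

Further compounds
F1 | step 9 | (3R)-3-hydroxy-2-[(2R,3R)-3-(4-methylphenylsulfonamido)-2-(triethylsilyloxy)butyl]cyclohex-1-en-1-yl trifluoromethanesulfonate | C[C@@H](NS(=O)(=O)c1ccc(C)cc1)[C@H](O[Si](CC)(CC)CC)CC1=C(OS(=O)(=O)C(F)(F)F)CCC[C@H]1O
F2 | step 9 | N-[(2R,3R)-4-{(6R)-2-[(5R)-5-(tert-butyldimethylsilyloxy)octyl]-6-hydroxycyclohex-1-en-1-yl}-3-(triethylsilyloxy)butan-2-yl]-4-methylbenzenesulfonamide | C[C@@H](NS(=O)(=O)c1ccc(C)cc1)[C@H](O[Si](CC)(CC)CC)CC1=C(CCCC[C@H](O[Si](C)(C)C(C)(C)C)CCC)CCC[C@H]1O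
F3 | step 9 | (1R)-3-[(5R)-5-(tert-butyldimethylsilyloxy)octyl]-2-[(2R,3R)-3-(4-methylphenylsulfonamido)-2-(triethylsilyloxy)butyl]cyclohex-2-en-1-yl methyl carbonate | C[C@@H](NS(=O)(=O)c1ccc(C)cc1)[C@H](O[Si](CC)(CC)CC)CC1=C(CCCC[C@H](O[Si](C)(C)C(C)(C)C)CCC)CCC[C@H]1OC(=O)OC
F4 | step 12 | (2R,3R,4aS,5S,8aR)-5-[(5R)-5-(tert-butyldimethylsilyloxy)octyl]-2-methyl-1-(4-methylphenylsulfonyl)-3-(triethylsilyloxy)decahydroquinoline | CC[Si](CC)(CC)O[C@@H]1C[C@H]2[C@@H](CCCC[C@H](O[Si](C)(C)C(C)(C)C)CCC)CCC[C@H]2N(S(=O)(=O)c3ccc(C)cc3)[C@@H]1C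
F5 | step 14 | tert-butyl (2R,3R,4aS,5S,8aR)-5-[(5R)-5-(tert-butyldimethylsilyloxy)octyl]-3-{[2-(diethoxyphosphoryl)acetyl]oxy}-2-methyloctahydroquinoline-1(2H)-carboxylate | CCOP(=O)(OCC)CC(=O)O[C@@H]1C[C@H]2[C@@H](CCCC[C@H](O[Si](C)(C)C(C)(C)C)CCC)CCC[C@H]2N(C(=O)OC(C)(C)C)[C@@H]1C
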